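If a flask stops at an equilibrium, then at one temperature the quotient Q of product over substrate left times coupling partner left must come out alike for every charge. We test this on the last row of each run, then carry forward a second quantity as a rough scale for the birch run.

| flask | substrate | coupling partner | free catalyst | time |
|---|---|---|---|---|
| ash | 0.500 M | 0.500 M | 0.0400 M |  |
| alder | 0.250 M | 0.250 M | 0.0400 M |  |
| maple | 0.500 M | 1.00 M | 0.0400 M |  |
| birch | 0.250 M | 0.500 M | 0.0800 M | 24 h |

| run | time / h | [product] / M |
|---|---|---|
| ash run | 4.8 | 0.2515 |
| ash run | 9.6 | 0.2955 |
| ash run | 14 | 0.3111 |
| ash run | 19 | 0.3184 |
| ash run | 24 | 0.3209 |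
| alder run | 4.8 | 0.0961 |
| alder run | 9.6 | 0.1210 |
| alder run | 14 | 0.1330 |
| alder run | 19 | 0.1369 |
| alder run | 24 | 0.1426 |
| maple run | 4.8 | 0.3427 |
| maple run | 9.6 | 0.3896 |
| maple run | 14 | 0.4043 |
| maple run | 19 | 0.4165 |
| maple run | 24 | 0.4187 |

(standard deviation of a reading: 0.002 M)

- reaction order in [coupling partner] at the outset, round the charge of the ash run, defined at two percent of the substrate turned into product
- reaction order in [substrate] at the outset, round the charge of the ash run, defined at two percent of the substrate turned into product (one fixed amount of product, the same in the runs compared)
- the alder run starts with 0.250 M less of substrate and of coupling partner than the ash run, and with no product. Compared where both hold the same amount of substrate, once fifteen percent of what the alder run was charged with has turned into product, is the alder run faster, slower or alike (within a tenth)?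
- product in the birch run at 24 h, as a share of the substrate charged

- Overall: substrate + coupling partner -> product, with free catalyst as catalyst.
- Constant volume, constant temperature.
- Readings of a species count what is bound in complexes too.
- An order is taken over about fifteen percent of the charge, up and down.

Write P for product, a and b for the substrate and coupling partner charged, and S = a − P and R = b − P for what is left. At 24 h, Q reads 10.0 L mol⁻¹ in the ash run, 12.4 L mol⁻¹ in the alder run and 8.86 L mol⁻¹ in the maple run. The gap between alder and maple is 3.54 L mol⁻¹, but the scatter of the readings moves the alder quotient by about 0.634 L mol⁻¹. So we do not take Q as a constant.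

We ask instead how far a one-way law has run. In the ash run the charges are equal, so the reciprocal of S less the reciprocal of a gives 3.58 L mol⁻¹ at 24 h. We call this the reach: the product k·t that the law rate = kSR needs to arrive at a reading. The alder run gives 5.31 L mol⁻¹ in the same way. With unequal charges the reach is ln(Ra/(Sb))/(b − a), so the maple run gives 2.55 L mol⁻¹.

Reading down the column, the alder reach is larger than the ash reach, and the ash reach is larger than the maple reach, as the coupling partner charged rises. The alder-to-maple ratio is 2.08 for the reach and 1.40 for Q, so the reach spreads wider across these runs than Q does. One k does not hold across these runs, and we use the reach as a rough scale and no more. The birch run has the coupling partner charge of the ash run, so we start from the ash reach. It also holds twice the free catalyst, and we assume that k follows the catalyst, though no run tests this. That gives a birch reach of 7.17 L mol⁻¹. Substrate is the limiting reagent in the birch run. Solving the reach for R/S gives 12.0, so S ends at 0.0227 M, and our estimate is 90.9%.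

The forecast gives 0.7 for the order in coupling partner, 0.9 for the order in substrate, faster for the alder comparison and 76% for the birch run. Its ground is that “the reaction stops at a reversible equilibrium, not through catalyst death”. Our estimate stands above its birch figure.

The birch run gives 93.4%, the orders are 0.87 and 1.0, and the alder run is faster, by a ratio of 4.3.

    free catalyst + coupling partner ⇌ catalyst-reagent complex, settled at all times (0.3710 L mol⁻¹)
    catalyst-reagent complex + substrate → product + free catalyst (52.56 L mol⁻¹ h⁻¹)
    2 coupling partner → lost reagent (0.2441 L mol⁻¹ h⁻¹)
    free catalyst → spent catalyst (0.05400 h⁻¹)

These steps hold no way back from product, and the k3 step gives free catalyst a half-life of 12.8 h. Put through the reach, the birch result gives 8.34 L mol⁻¹, more than the 7.17 L mol⁻¹ we carried. The alder run, with half of its substrate turned at 10.6 h, stood at a reach of 4.00 L mol⁻¹, more than the 3.58 L mol⁻¹ of the ash run at 24 h.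

The runs are simulated for an exercise, noise included.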